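## Analysis of the target

The target 35 is a ceramide whose amine part is a 17-carbon sphingoid chain, numbered from the CH2OH carbon C1, with nitrogen on C2 and hydroxyls on C1, C3 and C4. The chain carries an E double bond at C6=C7 and one extra carbon that bridges C12 and C13 as a trans-cyclopropane, and the nitrogen is acylated by (2R)-2-hydroxypentacosanoic acid. Apart from the three-membered ring the molecule is acyclic, so every stereocenter has to come from acyclic control. There are six: C2 (S), C3 (S) and C4 (R) form a contiguous amino-triol triad of the D-ribo (phytosphingosine) type, with C2–N/C3–O and C3–O/C4–O both anti in the extended chain; C12 (S) and C13 (S) are the ring carbons; C2' (R) carries the acyl hydroxyl. The ring lies eight bonds from C4, beyond the alkene and four methylenes, so it cannot be controlled from the head group and must be made as one enantiomer on its own fragment. The C6=C7 alkene is isolated, with no carbonyl or allylic heteroatom to fix its geometry, and together with the cyclopropane it rules out heterogeneous hydrogenation, hydrogenolytic deprotection, and cation or radical chemistry next to the ring. The polar head is prone to acyl and acetal migration, and the C25 chain makes late intermediates waxy and poorly soluble, which argues for attaching it last. The plan rests on the array C4(OH)–C5H2–C6H=C7H, a homoallylic alcohol: carbinol carbon, methylene and E alkene are exactly what an α-substituted allylboron reagent leaves when it adds to an aldehyde with allylic transposition.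

## Retrosynthetic reasoning

The first cut is the amide C–N bond, which divides 35 into aminotriol 25 and hydroxy acid 33. Cutting here keeps the insoluble C25 chain out of all stereochemistry-building steps. The forward reaction has to acylate nitrogen in the presence of four free hydroxyls, which the higher nucleophilicity of the amine toward active ester 34 should secure.

Acid 33 is traced to the unfunctionalised acid 26 by cutting its C2–O bond. An enolate oxidation under auxiliary control is chosen because it starts from the intact C25 chain and needs no long-chain C–C coupling. Auxiliary 27 is attached to give imide 29, the enolate is hydroxylated to 31, and the auxiliary is cleaved.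

Aminotriol 25 comes from 24 by removing carbamate, N,O-acetal and silyl ether in one acidic operation. All three groups were chosen so that no reductive or oxidative deprotection is needed once the alkene and cyclopropane are in place.

In 24 the C4–C5 bond is cut with transposition of the alkene from C6=C7 to a terminal C5=C6 vinyl group, giving aldehyde 7 (C1–C4) and secondary allylboronate 20 (C5–C17). A cut at C6=C7 would leave the geometry to an olefination or metathesis with no built-in bias. A cut at C3–C4 would require a β,γ-unsaturated aldehyde that slips into conjugation. The chosen cut makes one C–C bond, the C4 stereocenter and the E alkene in a single closed transition state and joins two fragments of similar size. The forward step must deliver E geometry and Re-face attack on 7.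

Aldehyde 7 is simplified by cutting the C3–C4 bond. The aldehyde carbon is masked as the vinyl group of silyl ether 5, which comes from allylic alcohol 4 and that from aldehyde 3 by anti-selective vinyl addition. Aldehyde 3 is the partial reduction product of the purchasable amino-acid-derived ester 1, which supplies C2 and the nitrogen.

Boronate 20 is cut at the C6–C7 bond. The vinyl group and the boron come from vinylboronate 17, and C7 comes from the oxygen-bearing carbon of carbamate 16. The forward reaction is a lithiation–borylation with 1,2-migration, which creates the boron-bearing stereocenter under control of a chiral diamine and is independent of the distant ring.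

Carbamate 16 derives from alcohol 15, and 15 from acid 14 and unsaturated acid 13, where the C10–C11 bond is cut as a carbonyl olefination between aldehyde 10 and phosphonium salt 11. C11 is a cyclopropylcarbinyl position, and a cation, radical or organometallic centre there would open the ring. An olefination keeps C11 closed-shell, and the extra alkene is removed by a concerted, metal-free hydrogen transfer.

Aldehyde 10 comes from alcohol 9, whose ring is opened retrosynthetically at the two bonds from the ring CH2 to C12 and C13. This leads to the E allylic alcohol 8, whose hydroxyl directs an enantioselective methylene transfer and whose E geometry becomes the trans ring.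

## Alternatives that were turned down

Alternative 1: The cyclopropane is cut at the two ring bonds that meet at C12, so that C12 arrives as an ester-bearing carbene carbon and C13 with the ring CH2 arrives as a terminal alkene. In the forward step an engineered heme protein would turn ethyl diazoacetate A3 into an iron carbene and transfer it to hex-1-ene A2, giving ethyl (1S,2S)-2-butylcyclopropane-1-carboxylate A1. Partial reduction of A1 would give aldehyde 10, and the route would continue unchanged.
- For it: the feedstocks A2 and A3 are cheap and achiral, the chiral controller is catalytic, and the step count to 10 (two steps) equals that of the chosen sequence. On atom economy it is stronger, since the chosen cyclopropanation uses a stoichiometric chiral ligand and excess Zn(CH2I)2.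
- Against it: A2 is an unactivated, volatile aliphatic 1-alkene and a poor carbene acceptor compared with styrenes. It binds weakly in a protein pocket, and the carbene from A3 dimerises in competition. The trans-(1S,2S) configuration of A1 depends on having a variant evolved for exactly this substrate class, and protein expression and anaerobic handling are added.
- Comparison: making A1 addresses only the three-membered ring and leaves C4 and the alkene unsolved, so it would put the weight of the route on a two-step side fragment. The hydroxyl-directed Zn(CH2I)2 cyclopropanation of 8 gives the same ring with predictable absolute sense from bench reagents, which leaves the risk in the fragment union where it is most productive.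

Alternative 2: The C3–C4 bond is cut as an aldol. The enamine formed from 2,2-dimethyl-1,3-dioxan-5-one A5 and (R)-proline A7 would add to 3-[(4-methoxyphenyl)methoxy]propanal A6. The product is the anti aldol (4R)-4-[(1R)-1-hydroxy-3-[(4-methoxyphenyl)methoxy]propyl]-2,2-dimethyl-1,3-dioxan-5-one A4, which holds C1–C6 with both carbinol centres and a ketone at C2.
- For it: the two adjacent oxygen stereocenters of A4 arise in one catalytic step from the achiral materials A5 and A6. On that point it is stronger than the chosen route, which takes C2 from the chiral pool and C3 from substrate control.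
- Against it: the linear, enolisable aldehyde A6 is a weak acceptor in such aldols and competes by self-condensation. After the key step, nitrogen must still be introduced at the C2 ketone of A4 by a reductive amination that has to create a third stereocenter with 2,3-anti control. The ether must then be removed and C6 oxidised to an aldehyde whose β-oxygen invites elimination. The C6=C7 bond would then come from an olefination of an unstabilised partner with no reliable E bias.
- Comparison: with A4 in hand the alkene geometry and a long protecting-group sequence remain open. The chosen plan spends its key step on C4 and the alkene together and reaches the full carbon skeleton in that step.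

Alternative 3: The C2–N and C3–O bonds are cut together. Catalytic K2OsO2(OH)4 A10 would convert the Z-allylic carbamate (2Z,4R,6E)-11-[(1S,2S)-2-butylcyclopropyl]-4-[(tert-butyldimethylsilyl)oxy]undeca-2,6-dien-1-yl N-[(pentafluorobenzoyl)oxy]carbamate A9 into a tethered imido osmium species. This adds nitrogen to C2 and oxygen to C3 from one face and closes the five-membered cyclic carbamate, giving (4S)-4-[(1S,2R,4E)-9-[(1S,2S)-2-butylcyclopropyl]-2-[(tert-butyldimethylsilyl)oxy]-1-hydroxynon-4-en-1-yl]-1,3-oxazolidin-2-one A8.
- For it: the tether fixes regiochemistry, syn addition to the Z alkene of A9 gives the required 2,3-anti amino alcohol, and allylic strain around the C4 silyl ether should direct the metal anti to it. Two heteroatom stereocenters arise in one step without a chiral-pool head group, which the chosen route cannot claim.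
- Against it: A9 already contains the E C6=C7 alkene, a second site for the oxidant A10 that only the kinetic advantage of the tether protects. A9 itself needs C4, a Z alkene and an E alkene to be assembled first, so the hard part of the chain is merely moved earlier. The cyclic carbamate in A8 must finally be opened under strongly basic conditions.
- Comparison: stereocontrol is relayed from a single centre in both plans, but the chosen one never exposes a diene such as A9 to an oxidant, and it builds the C6=C7 alkene and C4 in the step that joins the fragments.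

Key step: step 12

Assumption: ester 1 (the N-Boc N,O-acetonide methyl ester made from L-serine) and (+)-sparteine are taken as purchasable, and (+)-sparteine is taken to remove the hydrogen enantiotopic to the one removed by (−)-sparteine.

## Route

Step 1
Reactants: 1 methyl (4S)-3-(tert-butoxycarbonyl)-2,2-dimethyl-1,3-oxazolidine-4-carboxylate
Product: 3 tert-butyl (4S)-4-formyl-2,2-dimethyl-1,3-oxazolidine-3-carboxylate (Garner aldehyde), via aluminium hemiacetal 2 (not isolated)
Conditions: i-Bu2AlH (1.6 equiv), toluene, −78 °C; MeOH, then aq. KNaC4H4O6, rt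
Reagents that add atoms: none
Why: Partial reduction of an ester with i-Bu2AlH; at −78 °C the tetrahedral aluminium hemiacetal 2 persists and releases the aldehyde only on work-up, so over-reduction is avoided, and the neutral cold work-up leaves C2 untouched.

Step 2
Reactants: 3 tert-butyl (4S)-4-formyl-2,2-dimethyl-1,3-oxazolidine-3-carboxylate
Product: 4 tert-butyl (4S)-4-[(1R)-1-hydroxyprop-2-en-1-yl]-2,2-dimethyl-1,3-oxazolidine-3-carboxylate
Conditions: CH2=CHMgBr (1.5 equiv), THF, −78 to −40 °C; aq. NH4Cl; chromatography
Reagents that add atoms: vinylmagnesium bromide, C=C[Mg]Br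
Why: Grignard addition under Felkin–Anh (non-chelation) control: the nucleophile approaches anti to the ring nitrogen, so the anti (erythro) alcohol, which is C3 of the target, should predominate, and the minor syn epimer is removed by chromatography.

Step 3
Reactants: 4 tert-butyl (4S)-4-[(1R)-1-hydroxyprop-2-en-1-yl]-2,2-dimethyl-1,3-oxazolidine-3-carboxylate
Product: 5 tert-butyl (4S)-4-[(1R)-1-[(tert-butyldimethylsilyl)oxy]prop-2-en-1-yl]-2,2-dimethyl-1,3-oxazolidine-3-carboxylate
Conditions: TBSOTf (1.2 equiv), 2,6-lutidine, CH2Cl2, −78 to 0 °C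
Reagents that add atoms: tert-butyldimethylsilyl trifluoromethanesulfonate, CC(C)(C)[Si](C)(C)OS(=O)(=O)C(F)(F)F
Why: Silylation of a hindered secondary alcohol with a silyl triflate and a hindered base; the bulky non-chelating silyl ether is what later gives the aldehyde its Felkin-type facial bias.

Step 4
Reactants: 5 tert-butyl (4S)-4-[(1R)-1-[(tert-butyldimethylsilyl)oxy]prop-2-en-1-yl]-2,2-dimethyl-1,3-oxazolidine-3-carboxylate
Product: 7 tert-butyl (4S)-4-[(1S)-1-[(tert-butyldimethylsilyl)oxy]-2-oxoethyl]-2,2-dimethyl-1,3-oxazolidine-3-carboxylate, via ozonide 6 (not isolated)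
Conditions: O3, CH2Cl2, −78 °C; PPh3, −78 °C to rt; used at once
Reagents that add atoms: ozone, [O-][O+]=O
Why: Ozonolysis of the terminal alkene with reductive work-up; the conditions are neutral, so the α-silyloxy stereocenter should survive, and the change of descriptor from R to S is only a change of priorities.

Step 5
Reactants: 8 (2E)-hept-2-en-1-ol
Product: 9 [(1S,2S)-2-butylcyclopropyl]methanol
Conditions: Zn(CH2I)2·DME (from Et2Zn, CH2I2, DME), (4R,5R)-2-butyl-N,N,N',N'-tetramethyl-1,3,2-dioxaborolane-4,5-dicarboxamide (1.2 equiv), CH2Cl2, −10 °C to rt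
Reagents that add atoms: diiodomethane, ICI
Why: Charette asymmetric Simmons–Smith cyclopropanation: the zinc alkoxide of 8 binds the chiral dioxaborolane, which directs CH2 transfer to one alkene face; the addition is stereospecific, so the E alkene gives the trans ring, and the (4R,5R) ligand should give the (1S,2S) isomer (C12 and C13 of the target).

Step 6
Reactants: 9 [(1S,2S)-2-butylcyclopropyl]methanol
Product: 10 (1S,2S)-2-butylcyclopropane-1-carbaldehyde
Conditions: Dess–Martin periodinane, CH2Cl2, 0 °C to rt; solution concentrated cold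
Reagents that add atoms: none
Why: Dess–Martin oxidation of a primary alcohol; it is mild and non-basic, and the trans aldehyde is the thermodynamically preferred epimer in any case.

Step 7
Reactants: 10 (1S,2S)-2-butylcyclopropane-1-carbaldehyde; 11 (3-carboxypropyl)triphenylphosphonium bromide
Product: 13 (4Z)-5-[(1S,2S)-2-butylcyclopropyl]pent-4-enoic acid, via phosphorus ylide 12 (not isolated)
Conditions: 11, NaN(SiMe3)2 (2.1 equiv), THF, 0 °C; 10, −78 °C to rt; 1 M HCl
Reagents that add atoms: none
Why: Wittig olefination with a non-stabilised ylide forms the C10–C11 bond without any reactive centre at the cyclopropylcarbinyl carbon; the geometry (mainly Z) does not matter, and acid–base extraction separates the product from Ph3PO.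

Step 8
Reactants: 13 (4Z)-5-[(1S,2S)-2-butylcyclopropyl]pent-4-enoic acid
Product: 14 5-[(1S,2S)-2-butylcyclopropyl]pentanoic acid
Conditions: TsNHNH2 (excess, in portions), NaOAc, DME/H2O, reflux
Reagents that add atoms: none
Why: Diimide reduction: concerted syn transfer of two hydrogens with no metal surface and no radical or ionic intermediate, so the vinylcyclopropane is saturated without ring opening.

Step 9
Reactants: 14 5-[(1S,2S)-2-butylcyclopropyl]pentanoic acid
Product: 15 5-[(1S,2S)-2-butylcyclopropyl]pentan-1-ol
Conditions: LiAlH4, THF, 0 °C to reflux; aq. NaOH work-up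
Reagents that add atoms: none
Why: Hydride reduction of a carboxylic acid to the primary alcohol; the alkylcyclopropane is inert to LiAlH4.

Step 10
Reactants: 15 5-[(1S,2S)-2-butylcyclopropyl]pentan-1-ol
Product: 16 5-[(1S,2S)-2-butylcyclopropyl]pentyl N,N-di(propan-2-yl)carbamate
Conditions: i-Pr2NCOCl (1.3 equiv), Et3N, CH2Cl2, reflux
Reagents that add atoms: N,N-diisopropylcarbamoyl chloride, CC(C)N(C(C)C)C(=O)Cl
Why: Carbamoylation of a primary alcohol; the hindered carbamate is both the directing group for α-lithiation and the leaving group in the later 1,2-migration.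

Step 11
Reactants: 16 5-[(1S,2S)-2-butylcyclopropyl]pentyl N,N-di(propan-2-yl)carbamate; 17 2-ethenyl-4,4,5,5-tetramethyl-1,3,2-dioxaborolane
Product: 20 2-[(3S)-7-[(1S,2S)-2-butylcyclopropyl]hept-1-en-3-yl]-4,4,5,5-tetramethyl-1,3,2-dioxaborolane, via lithiated carbamate 18 (not isolated), via vinyl boronate complex 19 (not isolated)
Conditions: s-BuLi (1.3 equiv), (+)-sparteine (1.3 equiv), Et2O, −78 °C, 5 h; 17, −78 °C, 1 h; MgBr2·OEt2, then reflux
Reagents that add atoms: none
Why: Hoppe-type enantioselective deprotonation followed by lithiation–borylation: s-BuLi/(+)-sparteine removes the pro-R hydrogen next to oxygen to give the configurationally stable (R)-lithio species 18, 17 traps it with retention as complex 19, and Lewis acid and warming trigger the 1,2-metallate shift in which vinyl migrates from boron to carbon anti to the departing carbamate (inversion), which leaves boron on an S-configured allylic carbon.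

Step 12
Reactants: 20 2-[(3S)-7-[(1S,2S)-2-butylcyclopropyl]hept-1-en-3-yl]-4,4,5,5-tetramethyl-1,3,2-dioxaborolane; 7 tert-butyl (4S)-4-[(1S)-1-[(tert-butyldimethylsilyl)oxy]-2-oxoethyl]-2,2-dimethyl-1,3-oxazolidine-3-carboxylate
Product: 24 tert-butyl (4S)-4-[(1S,2R,4E)-9-[(1S,2S)-2-butylcyclopropyl]-1-[(tert-butyldimethylsilyl)oxy]-2-hydroxynon-4-en-1-yl]-2,2-dimethyl-1,3-oxazolidine-3-carboxylate, via butyl boronate complex 21 (not isolated), via borinic ester 22 (not isolated), via borinate 23 (not isolated)
Conditions: 20 (1.2 equiv), n-BuLi (1.2 equiv), THF, −78 °C; (CF3CO)2O (1.4 equiv), −78 °C; 7 (1.0 equiv), −78 °C, then to rt; aq. NaHCO3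
Reagents that add atoms: none
Why: n-BuLi adds to boron of 20 to give complex 21, and (CF3CO)2O acylates one pinacol oxygen and opens the dioxaborolane to the more Lewis-acidic borinic ester 22 without touching the boron-bearing stereocenter. Aldehyde 7 then binds to boron through oxygen, and the allyl group is transferred through a closed six-membered chair transition state (type 1 allylboration of an α-substituted allylboron reagent, the known E-selective borinic ester variant) with allylic transposition: the C4–C5 bond forms at the former terminal CH2, the double bond moves to C6=C7, and no ring is closed. With only a butyl group and one alkoxide left on boron, the C8 chain can sit pseudo-equatorial, and this makes the new alkene E. In that chair the S configuration of the boron-bearing carbon places the allyl terminus on the Re face of the aldehyde, which gives 4R, so the new stereocenter and the alkene geometry are both controlled by the centre set in step 11. The step needs E over Z and Re over Si selectivity; both depend on complete conversion of 20 into 22 before 7 is added, because unactivated pinacol ester reacts through the other chair (Z alkene, opposite face), and on keeping 22 cold so that it does not undergo a 1,3-boron shift. The Re face is also the one that the α-silyloxy aldehyde prefers by itself under non-chelating conditions (polar Felkin–Anh, 3,4-anti), so reagent and substrate control are matched. Aqueous work-up hydrolyses borinate 23 to the free C4 alcohol.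

Step 13
Reactants: 24 tert-butyl (4S)-4-[(1S,2R,4E)-9-[(1S,2S)-2-butylcyclopropyl]-1-[(tert-butyldimethylsilyl)oxy]-2-hydroxynon-4-en-1-yl]-2,2-dimethyl-1,3-oxazolidine-3-carboxylate
Product: 25 (2S,3S,4R,6E)-2-amino-11-[(1S,2S)-2-butylcyclopropyl]undec-6-ene-1,3,4-triol
Conditions: 3 M aq. HCl, MeOH/THF, rt to 40 °C; aq. NaOH to pH 11
Reagents that add atoms: none
Why: Acid hydrolysis removes the N,O-acetonide, the Boc group and the silyl ether in one operation; the isolated alkene, the homoallylic alcohol and the dialkylcyclopropane are not ionised by dilute aqueous acid at this temperature, and the aqueous medium prevents re-acetalisation by the released acetone.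

Step 14
Reactants: 26 pentacosanoic acid; 27 (4R)-4-benzyl-1,3-oxazolidin-2-one
Product: 29 (4R)-4-benzyl-3-pentacosanoyl-1,3-oxazolidin-2-one, via mixed anhydride 28 (not isolated)
Conditions: t-BuCOCl, Et3N, THF, −20 to 0 °C; 27, LiCl, rt
Reagents that add atoms: none
Why: N-acylation of an Evans oxazolidinone through the mixed pivalic anhydride; the hindered pivaloyl carbonyl directs attack to the fatty acyl carbon.

Step 15
Reactants: 29 (4R)-4-benzyl-3-pentacosanoyl-1,3-oxazolidin-2-one
Product: 31 (4R)-4-benzyl-3-[(2R)-2-hydroxypentacosanoyl]-1,3-oxazolidin-2-one, via sodium enolate 30 (not isolated)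
Conditions: NaN(SiMe3)2 (1.2 equiv), THF, −78 °C; 2-(benzenesulfonyl)-3-phenyloxaziridine (1.5 equiv), −78 °C; AcOH
Reagents that add atoms: 2-(benzenesulfonyl)-3-phenyloxaziridine, O=S(=O)(c1ccccc1)N1OC1c1ccccc1
Why: Evans asymmetric enolate hydroxylation with a Davis oxaziridine: the chelated Z sodium enolate is attacked by the electrophilic oxygen on the face opposite the benzyl group, which for the (4R) auxiliary gives the 2R alcohol.

Step 16
Reactants: 31 (4R)-4-benzyl-3-[(2R)-2-hydroxypentacosanoyl]-1,3-oxazolidin-2-one
Product: 33 (2R)-2-hydroxypentacosanoic acid, via peroxy acid 32 (not isolated)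
Conditions: LiOH, H2O2 (30% aq.), THF/H2O, 0 °C to rt; aq. Na2SO3; 1 M HCl
Reagents that add atoms: hydrogen peroxide, OO
Why: Hydroperoxide cleavage of the imide at the exocyclic carbonyl gives the peroxy acid, which sulfite reduces to the acid; the conditions do not epimerise the α-hydroxy centre, and the auxiliary is recovered.

Step 17
Reactants: 25 (2S,3S,4R,6E)-2-amino-11-[(1S,2S)-2-butylcyclopropyl]undec-6-ene-1,3,4-triol; 33 (2R)-2-hydroxypentacosanoic acid
Product: 35 (2R)-N-[(2S,3S,4R,6E)-11-[(1S,2S)-2-butylcyclopropyl]-1,3,4-trihydroxyundec-6-en-2-yl]-2-hydroxypentacosanamide, via benzotriazolyl ester 34 (not isolated)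
Conditions: EDC·HCl (1.3 equiv), HOBt (1.3 equiv), THF/CH2Cl2, 40 °C
Reagents that add atoms: none
Why: Carbodiimide amidation through the hydroxybenzotriazole active ester; the primary amine is far more nucleophilic than the hydroxyls toward this ester, so N-acylation should be selective without protecting groups, and no stereocenter is touched.

## Compound list

1 | methyl (4S)-3-(tert-butoxycarbonyl)-2,2-dimethyl-1,3-oxazolidine-4-carboxylate | CC(C)(C)OC(=O)N1[C@@H](COC1(C)C)C(=O)OC | starting material
2 | tert-butyl (4S)-4-{[bis(2-methylpropyl)alumanyl]oxy(methoxy)methyl}-2,2-dimethyl-1,3-oxazolidine-3-carboxylate (both epimers at the acetal carbon) | CC(C)(C)OC(=O)N1[C@@H](COC1(C)C)C(OC)O[Al](CC(C)C)CC(C)C | intermediate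
3 | tert-butyl (4S)-4-formyl-2,2-dimethyl-1,3-oxazolidine-3-carboxylate | CC(C)(C)OC(=O)N1[C@@H](COC1(C)C)C=O | intermediate
4 | tert-butyl (4S)-4-[(1R)-1-hydroxyprop-2-en-1-yl]-2,2-dimethyl-1,3-oxazolidine-3-carboxylate | CC(C)(C)OC(=O)N1[C@@H](COC1(C)C)[C@H](O)C=C | intermediate
5 | tert-butyl (4S)-4-[(1R)-1-[(tert-butyldimethylsilyl)oxy]prop-2-en-1-yl]-2,2-dimethyl-1,3-oxazolidine-3-carboxylate | CC(C)(C)OC(=O)N1[C@@H](COC1(C)C)[C@H](O[Si](C)(C)C(C)(C)C)C=C | intermediate
6 | tert-butyl (4S)-4-[(S)-[(tert-butyldimethylsilyl)oxy](1,2,4-trioxolan-3-yl)methyl]-2,2-dimethyl-1,3-oxazolidine-3-carboxylate (both epimers at the trioxolane carbon) | CC(C)(C)OC(=O)N1[C@@H](COC1(C)C)[C@H](O[Si](C)(C)C(C)(C)C)C2OCOO2 | intermediate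
7 | tert-butyl (4S)-4-[(1S)-1-[(tert-butyldimethylsilyl)oxy]-2-oxoethyl]-2,2-dimethyl-1,3-oxazolidine-3-carboxylate | CC(C)(C)OC(=O)N1[C@@H](COC1(C)C)[C@H](O[Si](C)(C)C(C)(C)C)C=O | intermediate
8 | (2E)-hept-2-en-1-ol | CCCC/C=C/CO | starting material
9 | [(1S,2S)-2-butylcyclopropyl]methanol | OC[C@H]1C[C@@H]1CCCC | intermediate
10 | (1S,2S)-2-butylcyclopropane-1-carbaldehyde | O=C[C@H]1C[C@@H]1CCCC | intermediate
11 | (3-carboxypropyl)triphenylphosphonium bromide | OC(=O)CCC[P+](c1ccccc1)(c1ccccc1)c1ccccc1.[Br-] | starting material
12 | sodium 4-(triphenyl-λ5-phosphanylidene)butanoate | [Na+].[O-]C(=O)CCC=P(c1ccccc1)(c1ccccc1)c1ccccc1 | intermediate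
13 | (4Z)-5-[(1S,2S)-2-butylcyclopropyl]pent-4-enoic acid | OC(=O)CC/C=C\[C@H]1C[C@@H]1CCCC | intermediate
14 | 5-[(1S,2S)-2-butylcyclopropyl]pentanoic acid | OC(=O)CCCC[C@H]1C[C@@H]1CCCC | intermediate
15 | 5-[(1S,2S)-2-butylcyclopropyl]pentan-1-ol | OCCCCC[C@H]1C[C@@H]1CCCC | intermediate
16 | 5-[(1S,2S)-2-butylcyclopropyl]pentyl N,N-di(propan-2-yl)carbamate | CC(C)N(C(C)C)C(=O)OCCCCC[C@H]1C[C@@H]1CCCC | intermediate
17 | 2-ethenyl-4,4,5,5-tetramethyl-1,3,2-dioxaborolane | C=CB1OC(C)(C)C(C)(C)O1 | starting material
18 | (1R)-5-[(1S,2S)-2-butylcyclopropyl]-1-lithiopentyl N,N-di(propan-2-yl)carbamate, as its (+)-sparteine complex | CC(C)N(C(C)C)C(=O)O[C@H]([Li])CCCC[C@H]1C[C@@H]1CCCC | intermediate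
19 | lithium {(1R)-5-[(1S,2S)-2-butylcyclopropyl]-1-[(dipropan-2-ylcarbamoyl)oxy]pentyl}(ethenyl)(2,3-dimethylbutane-2,3-diolato)borate | CC(C)N(C(C)C)C(=O)O[C@H]([B-]2(C=C)OC(C)(C)C(C)(C)O2)CCCC[C@H]1C[C@@H]1CCCC.[Li+] | intermediate
20 | 2-[(3S)-7-[(1S,2S)-2-butylcyclopropyl]hept-1-en-3-yl]-4,4,5,5-tetramethyl-1,3,2-dioxaborolane | C=C[C@@H](B1OC(C)(C)C(C)(C)O1)CCCC[C@H]2C[C@@H]2CCCC | intermediate
21 | lithium butyl[(3S)-7-[(1S,2S)-2-butylcyclopropyl]hept-1-en-3-yl](2,3-dimethylbutane-2,3-diolato)borate | C=C[C@@H]([B-]1(CCCC)OC(C)(C)C(C)(C)O1)CCCC[C@H]2C[C@@H]2CCCC.[Li+] | intermediate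
22 | 3-({butyl[(3S)-7-[(1S,2S)-2-butylcyclopropyl]hept-1-en-3-yl]boranyl}oxy)-2,3-dimethylbutan-2-yl trifluoroacetate | C=C[C@@H](B(CCCC)OC(C)(C)C(C)(C)OC(=O)C(F)(F)F)CCCC[C@H]1C[C@@H]1CCCC | intermediate
23 | O-borinate of 24: the C4 oxygen of 24 bonded to B(butyl)[O–C(CH3)2–C(CH3)2–OC(O)CF3] | CC(C)(C)OC(=O)N1[C@@H](COC1(C)C)[C@H](O[Si](C)(C)C(C)(C)C)[C@H](OB(CCCC)OC(C)(C)C(C)(C)OC(=O)C(F)(F)F)C/C=C/CCCC[C@H]2C[C@@H]2CCCC | intermediate
24 | tert-butyl (4S)-4-[(1S,2R,4E)-9-[(1S,2S)-2-butylcyclopropyl]-1-[(tert-butyldimethylsilyl)oxy]-2-hydroxynon-4-en-1-yl]-2,2-dimethyl-1,3-oxazolidine-3-carboxylate | CC(C)(C)OC(=O)N1[C@@H](COC1(C)C)[C@H](O[Si](C)(C)C(C)(C)C)[C@H](O)C/C=C/CCCC[C@H]2C[C@@H]2CCCC | intermediate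
25 | (2S,3S,4R,6E)-2-amino-11-[(1S,2S)-2-butylcyclopropyl]undec-6-ene-1,3,4-triol | N[C@@H](CO)[C@H](O)[C@H](O)C/C=C/CCCC[C@H]1C[C@@H]1CCCC | intermediate
26 | pentacosanoic acid | CCCCCCCCCCCCCCCCCCCCCCCCC(=O)O | starting material
27 | (4R)-4-benzyl-1,3-oxazolidin-2-one | O=C1OC[C@@H](Cc2ccccc2)N1 | starting material
28 | pentacosanoic 2,2-dimethylpropanoic anhydride | CCCCCCCCCCCCCCCCCCCCCCCCC(=O)OC(=O)C(C)(C)C | intermediate
29 | (4R)-4-benzyl-3-pentacosanoyl-1,3-oxazolidin-2-one | CCCCCCCCCCCCCCCCCCCCCCCCC(=O)N1[C@H](Cc2ccccc2)COC1=O | intermediate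
30 | sodium (1Z)-1-[(4R)-4-benzyl-2-oxo-1,3-oxazolidin-3-yl]pentacos-1-en-1-olate | CCCCCCCCCCCCCCCCCCCCCCC/C=C(\[O-])N1[C@H](Cc2ccccc2)COC1=O.[Na+] | intermediate
31 | (4R)-4-benzyl-3-[(2R)-2-hydroxypentacosanoyl]-1,3-oxazolidin-2-one | CCCCCCCCCCCCCCCCCCCCCCC[C@@H](O)C(=O)N1[C@H](Cc2ccccc2)COC1=O | intermediate
32 | (2R)-2-hydroxypentacosaneperoxoic acid (present as its lithium salt) | CCCCCCCCCCCCCCCCCCCCCCC[C@@H](O)C(=O)OO | intermediate
33 | (2R)-2-hydroxypentacosanoic acid | CCCCCCCCCCCCCCCCCCCCCCC[C@@H](O)C(=O)O | intermediate
34 | 1H-benzotriazol-1-yl (2R)-2-hydroxypentacosanoate | CCCCCCCCCCCCCCCCCCCCCCC[C@@H](O)C(=O)On1nnc2ccccc12 | intermediate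
35 | (2R)-N-[(2S,3S,4R,6E)-11-[(1S,2S)-2-butylcyclopropyl]-1,3,4-trihydroxyundec-6-en-2-yl]-2-hydroxypentacosanamide | CCCCCCCCCCCCCCCCCCCCCCC[C@@H](O)C(=O)N[C@@H](CO)[C@H](O)[C@H](O)C/C=C/CCCC[C@H]1C[C@@H]1CCCC | target

## Step count and least certain steps

Total step count: 17 (aldehyde branch 4, boronate branch 7, union and deprotection 2, acid branch 3, final acylation 1). Longest linear sequence: 10 steps (steps 5 to 13, then step 17), starting from 8.

Step 12 (key step). The most likely failure is incomplete conversion of 20 into borinic ester 22, or a 1,3-boron shift of 22 before the aldehyde arrives. Either would erode the E geometry and the C4 configuration together. Slow addition to the hindered α-branched aldehyde and epimerisation of 7 during a long reaction time are the second concern.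
Fallback: setting out from 7 and 15 and returning at 24, the C4–C5 bond and the alkene are made in separate operations. Alcohol 15 is oxidised with Dess–Martin periodinane to 5-[(1S,2S)-2-butylcyclopropyl]pentanal F1, which is methylenated with Ph3P=CH2 to (1S,2S)-1-butyl-2-(hex-5-en-1-yl)cyclopropane F2. Aldehyde 7 is allylated with B-allyldiisopinocampheylborane of the (−)-α-pinene series (Brown allylation, Re-face delivery, matched with the Felkin preference), which gives tert-butyl (4S)-4-[(1S,2R)-1-[(tert-butyldimethylsilyl)oxy]-2-hydroxypent-4-en-1-yl]-2,2-dimethyl-1,3-oxazolidine-3-carboxylate F3. Cross-metathesis of F3 with an excess of F2, using the second-generation Grubbs catalyst (H2IMes)(PCy3)Cl2Ru=CHPh in CH2Cl2 at 40 °C, should give 24, with E expected to predominate and the Z isomer removed by chromatography.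

Step 11. Ate-complex formation with the small, electron-poor vinylboronate 17 may be slow or reversible in the presence of the diamine, and the 1,2-migration may be incomplete. Partial racemisation of 18 on warming, or return to 16, would follow.
Fallback: from 16, the lithiated carbamate is first trapped with Me3SnCl (retention) to give (1R)-5-[(1S,2S)-2-butylcyclopropyl]-1-(trimethylstannyl)pentyl N,N-di(propan-2-yl)carbamate F4, which is purified and checked for enantiopurity. Tin–lithium exchange with n-BuLi in Et2O at −78 °C (retention) regenerates the lithio species free of diamine. Borylation with 17 and migration with MgBr2·OEt2 then return to 20.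

Step 2. Facial selectivity of the Grignard addition to 3 may be only moderate, and the separation of the epimeric alcohols may be difficult, so that syn material is carried forward.
Fallback: from 3, LiC≡CSiMe3 in THF with HMPA at −78 °C (strictly non-chelating, higher anti preference) gives tert-butyl (4S)-4-[(1R)-1-hydroxy-3-(trimethylsilyl)prop-2-yn-1-yl]-2,2-dimethyl-1,3-oxazolidine-3-carboxylate F5. K2CO3 in MeOH removes the silyl group to give tert-butyl (4S)-4-[(1R)-1-hydroxyprop-2-yn-1-yl]-2,2-dimethyl-1,3-oxazolidine-3-carboxylate F6. Semihydrogenation with H2 over Pd/CaCO3 poisoned with Pb(OAc)2 and quinoline returns to 4.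

Step 15. The C25 imide or its sodium enolate may precipitate from THF at −78 °C, leading to incomplete enolisation, incomplete oxygen transfer, or imide cleavage on prolonged exposure to base.
Fallback: from 29, the titanium enolate (TiCl4, Et3N, CH2Cl2, 0 °C to rt, where the chain stays dissolved) is oxidised with two equivalents of TEMPO, a radical aminoxylation on the face opposite the benzyl group. This gives (4R)-4-benzyl-3-[(2R)-2-[(2,2,6,6-tetramethylpiperidin-1-yl)oxy]pentacosanoyl]-1,3-oxazolidin-2-one F7. Zn dust in AcOH/THF cleaves the N–O bond and returns to 31.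

Step 17. Poor solubility of both waxy partners may slow the amidation enough for the activated, unprotected hydroxy acid to esterify itself or the product hydroxyls.
Fallback: from 33, acetylation (Ac2O, pyridine) gives (2R)-2-(acetyloxy)pentacosanoic acid F8, which is converted with N-hydroxysuccinimide and EDC·HCl into its isolable active ester 2,5-dioxopyrrolidin-1-yl (2R)-2-(acetyloxy)pentacosanoate F9. Acylation of 25 with F9 (Et3N, THF, 40 °C) gives (2R)-1-{[(2S,3S,4R,6E)-11-[(1S,2S)-2-butylcyclopropyl]-1,3,4-trihydroxyundec-6-en-2-yl]amino}-1-oxopentacosan-2-yl acetate F10. Catalytic NaOMe in MeOH removes the acetate, and any stray O-acyl groups, to return to 35.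

## Further compounds

F1 | step 12 | 5-[(1S,2S)-2-butylcyclopropyl]pentanal | O=CCCCC[C@H]1C[C@@H]1CCCC
F2 | step 12 | (1S,2S)-1-butyl-2-(hex-5-en-1-yl)cyclopropane | C=CCCCC[C@H]1C[C@@H]1CCCC
F3 | step 12 | tert-butyl (4S)-4-[(1S,2R)-1-[(tert-butyldimethylsilyl)oxy]-2-hydroxypent-4-en-1-yl]-2,2-dimethyl-1,3-oxazolidine-3-carboxylate | CC(C)(C)OC(=O)N1[C@@H](COC1(C)C)[C@H](O[Si](C)(C)C(C)(C)C)[C@H](O)CC=C
F4 | step 11 | (1R)-5-[(1S,2S)-2-butylcyclopropyl]-1-(trimethylstannyl)pentyl N,N-di(propan-2-yl)carbamate | CC(C)N(C(C)C)C(=O)O[C@H]([Sn](C)(C)C)CCCC[C@H]1C[C@@H]1CCCC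
F5 | step 2 | tert-butyl (4S)-4-[(1R)-1-hydroxy-3-(trimethylsilyl)prop-2-yn-1-yl]-2,2-dimethyl-1,3-oxazolidine-3-carboxylate | CC(C)(C)OC(=O)N1[C@@H](COC1(C)C)[C@H](O)C#C[Si](C)(C)C
F6 | step 2 | tert-butyl (4S)-4-[(1R)-1-hydroxyprop-2-yn-1-yl]-2,2-dimethyl-1,3-oxazolidine-3-carboxylate | CC(C)(C)OC(=O)N1[C@@H](COC1(C)C)[C@H](O)C#C
F7 | step 15 | (4R)-4-benzyl-3-[(2R)-2-[(2,2,6,6-tetramethylpiperidin-1-yl)oxy]pentacosanoyl]-1,3-oxazolidin-2-one | CCCCCCCCCCCCCCCCCCCCCCC[C@@H](ON1C(C)(C)CCCC1(C)C)C(=O)N2[C@H](Cc3ccccc3)COC2=O
F8 | step 17 | (2R)-2-(acetyloxy)pentacosanoic acid | CCCCCCCCCCCCCCCCCCCCCCC[C@@H](OC(C)=O)C(=O)O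
F9 | step 17 | 2,5-dioxopyrrolidin-1-yl (2R)-2-(acetyloxy)pentacosanoate | CCCCCCCCCCCCCCCCCCCCCCC[C@@H](OC(C)=O)C(=O)ON1C(=O)CCC1=O
F10 | step 17 | (2R)-1-{[(2S,3S,4R,6E)-11-[(1S,2S)-2-butylcyclopropyl]-1,3,4-trihydroxyundec-6-en-2-yl]amino}-1-oxopentacosan-2-yl acetate | CCCCCCCCCCCCCCCCCCCCCCC[C@@H](OC(C)=O)C(=O)N[C@@H](CO)[C@H](O)[C@H](O)C/C=C/CCCC[C@H]1C[C@@H]1CCCC
A1 | alternative 1 | ethyl (1S,2S)-2-butylcyclopropane-1-carboxylate | CCOC(=O)[C@H]1C[C@@H]1CCCC
A2 | alternative 1 | hex-1-ene | C=CCCCC
A3 | alternative 1 | ethyl diazoacetate | CCOC(=O)C=[N+]=[N-]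
A4 | alternative 2 | (4R)-4-[(1R)-1-hydroxy-3-[(4-methoxyphenyl)methoxy]propyl]-2,2-dimethyl-1,3-dioxan-5-one | O=C1COC(C)(C)O[C@@H]1[C@H](O)CCOCc1ccc(OC)cc1
A5 | alternative 2 | 2,2-dimethyl-1,3-dioxan-5-one | CC1(C)OCC(=O)CO1
A6 | alternative 2 | 3-[(4-methoxyphenyl)methoxy]propanal | O=CCCOCc1ccc(OC)cc1
A7 | alternative 2 | (R)-proline | OC(=O)[C@H]1CCCN1
A8 | alternative 3 | (4S)-4-[(1S,2R,4E)-9-[(1S,2S)-2-butylcyclopropyl]-2-[(tert-butyldimethylsilyl)oxy]-1-hydroxynon-4-en-1-yl]-1,3-oxazolidin-2-one | O=C1N[C@@H](CO1)[C@H](O)[C@H](O[Si](C)(C)C(C)(C)C)C/C=C/CCCC[C@H]2C[C@@H]2CCCC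
A9 | alternative 3 | (2Z,4R,6E)-11-[(1S,2S)-2-butylcyclopropyl]-4-[(tert-butyldimethylsilyl)oxy]undeca-2,6-dien-1-yl N-[(pentafluorobenzoyl)oxy]carbamate | O=C(NOC(=O)c1c(F)c(F)c(F)c(F)c1F)OC/C=C\[C@H](O[Si](C)(C)C(C)(C)C)C/C=C/CCCC[C@H]2C[C@@H]2CCCC
A10 | alternative 3 | dipotassium tetrahydroxidodioxidoosmate | [K+].[K+].O[Os-2](O)(O)(O)(=O)=O
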